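The ten-membered carbocycle (ring A) is disconnected at the C4–C5 epoxide. The epoxide is taken back to the ring-cis C4=C5 alkene, and that alkene to a C5 vinyl group and a C4 isopropenyl terminus. One ring-closing metathesis therefore forms ring A and its only missing C–C bond, with the alkene geometry the cis epoxide needs. The step exploits the cis junction at C6–C7 of the α-methylene-γ-lactone (ring B) and the ring-cis C1=C10 enoate, which hold C5 and C4 on one side. The precursor is the cis lactone with a C6 vinyl group and a C7 chain carrying the C8 acetate, the C9 epoxy ester, the C10 methyl enoate and the C4 isopropenyl end.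

Key step: step 13

Remark: germacrane numbering is used (ring A = C1–C10; ring B = O, C6, C7, C11, C12; C13 methylene; C14 ester carbon; C15 methyl). The 8,9-diol is threo, which non-chelation addition to a C9 aldehyde does not give, so C9 is made as the 9R epimer and inverted when the epoxy acid is attached. The descriptors at C6 and C7 change along the route through priority switches only.

Step 1
Reactants: 1 (R)-2,3-O-isopropylideneglyceraldehyde; 2 methyl acrylate
Product: 3 methyl 2-{[(4R)-2,2-dimethyl-1,3-dioxolan-4-yl](hydroxy)methyl}prop-2-enoate (both carbinol epimers)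
Conditions: DABCO (0.5 equiv), 1,4-dioxane/H2O (1:1), rt, 2–4 d
Reagents that add atoms: none
Why: Morita–Baylis–Hillman reaction, in which DABCO adds to the acrylate and the resulting enolate attacks the α-alkoxy aldehyde; the new carbinol centre forms as an epimer mixture that is erased in step 2, and the dioxolane centre is not touched.

Step 2
Reactants: 3 Morita–Baylis–Hillman alcohol
Product: 4 methyl (2Z)-2-(bromomethyl)-3-[(4S)-2,2-dimethyl-1,3-dioxolan-4-yl]prop-2-enoate
Conditions: NBS, Me2S, CH2Cl2, 0 °C to rt
Reagents that add atoms: N-bromosuccinimide, O=C1CCC(=O)N1Br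
Why: Bromination of a Morita–Baylis–Hillman alcohol through its alkoxysulfonium salt proceeds with allylic transposition (SN2′) and should give the thermodynamically favoured (Z)-2-(bromomethyl)enoate, ester trans to the dioxolane, under neutral conditions that spare the acetal.

Step 3
Reactants: 4 allylic bromide; 5 acrolein
Product: 7 (4S,5S)-4-[(4S)-2,2-dimethyl-1,3-dioxolan-4-yl]-5-ethenyl-3-methylideneoxolan-2-one (cis lactone), via hydroxy ester 6 (not isolated)
Conditions: indium powder, THF/H2O (1:1), rt; then TsOH·H2O (5 mol%), CH2Cl2, rt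
Reagents that add atoms: none
Why: Indium-mediated Barbier 2-(alkoxycarbonyl)allylation followed by acid-catalysed lactonisation: the allylindium reacts through C7 (SE2′) in a chair transition state with the vinyl group equatorial and the C8 substituent axial, as the Z geometry dictates, which gives the syn adduct and hence the cis lactone; 1,3-allylic strain keeps C8–H in the alkene plane and the aldehyde should approach C7 anti to the C8–C9 bond with the C8–O bond outside, the sterically and electronically preferred arrangement, which sets C6 and C7 (4S,5S in 7).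

Step 4
Reactants: 7 lactone acetonide
Product: 8 (4R,5S)-4-[(1S)-1,2-dihydroxyethyl]-5-ethenyl-3-methylideneoxolan-2-one
Conditions: AcOH/H2O (4:1), 40 °C
Reagents that add atoms: none
Why: Acid hydrolysis of a terminal isopropylidene acetal is far faster than acid-catalysed opening or transposition of a γ-lactone, so the diol should be freed with the C6–O lactone intact.

Step 5
Reactants: 8 diol
Product: 9 (4S,5S)-4-[(1S)-1,2-bis(triethylsilyloxy)ethyl]-5-ethenyl-3-methylideneoxolan-2-one
Conditions: TESCl, imidazole, DMF, 0 °C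
Reagents that add atoms: chlorotriethylsilane, CC[Si](Cl)(CC)CC
Why: Standard silylation of a primary and a secondary hydroxyl with a chlorosilane and imidazole, run at once so that the free C8 hydroxyl has no time to attack the lactone carbonyl.

Step 6
Reactants: 9 bis-silyl ether
Product: 10 (2S)-2-[(2S,3S)-2-ethenyl-4-methylidene-5-oxooxolan-3-yl]-2-(triethylsilyloxy)acetaldehyde
Conditions: (COCl)2, DMSO, CH2Cl2, −78 to −40 °C; then Et3N, −78 to 0 °C
Reagents that add atoms: none
Why: Swern oxidation of triethylsilyl ethers, in which the chlorosulfonium reagent cleaves and oxidises the primary silyl ether directly to the aldehyde while the secondary one is inert; amine treatment at low temperature should not epimerise C8.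

Step 7
Reactants: 11 4-methylpent-4-enal; 12 methyl (triphenylphosphoranylidene)acetate
Product: 14 methyl (2Z)-2-iodo-6-methylhepta-2,6-dienoate, via iodo ylide 13 (not isolated)
Conditions: NIS, CH2Cl2, −20 °C; then 11, 0 °C to rt
Reagents that add atoms: N-iodosuccinimide, O=C1CCC(=O)N1I
Why: Iodination of the stabilised ylide (the succinimide anion released acts as the base) followed by Wittig olefination in one pot is a known route to α-iodoenoates and places the ester trans to the alkyl chain, which is the 2Z isomer.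

Step 8
Reactants: 10 aldehyde; 14 iodoenoate
Product: 15 methyl (2E)-2-{(1R,2S)-2-[(2S,3S)-2-ethenyl-4-methylidene-5-oxooxolan-3-yl]-1-hydroxy-2-(triethylsilyloxy)ethyl}-6-methylhepta-2,6-dienoate
Conditions: CrCl2 (excess), NiCl2 (cat.), DMSO, rt
Reagents that add atoms: none
Why: Nozaki–Hiyama–Kishi coupling, in which zerovalent nickel inserts into the C–I bond with retention and transmetalation gives an alkenyl species of trivalent chromium that adds only to the aldehyde and leaves lactone, esters and enoates alone; under non-chelation control the C8 silyloxy group lies anti to the incoming alkenyl group, so the 8,9-anti (9R) carbinol should predominate, which is the epimer wanted for inversion in step 10.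

Step 9
Reactants: 16 (S)-2-methylglycidol
Product: 17 (2R)-2-methyloxirane-2-carboxylic acid
Conditions: RuCl3·xH2O (cat.), NaIO4, MeCN/EtOAc/H2O, 0 °C to rt
Reagents that add atoms: water, O
Why: Catalytic ruthenium tetroxide oxidation of primary 2,3-epoxy alcohols to glycidic acids is established and does not touch the quaternary epoxide centre, whose descriptor changes from S to R only because the priorities change.

Step 10
Reactants: 15 (9R) alcohol; 17 epoxy acid
Product: 18 methyl (2E)-2-{(1S,2S)-2-[(2S,3S)-2-ethenyl-4-methylidene-5-oxooxolan-3-yl]-1-{[(2R)-2-methyloxirane-2-carbonyl]oxy}-2-(triethylsilyloxy)ethyl}-6-methylhepta-2,6-dienoate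
Conditions: PPh3 and DIAD premixed, toluene, 0 °C; then 17 and 15, 0 °C to rt
Reagents that add atoms: none
Why: Mitsunobu esterification, in which the preformed phosphine–azodicarboxylate betaine activates the C9 hydroxyl and the carboxylate displaces it by SN2 with inversion, turning 9R into the required 9S while the ester is attached; the C8 silyl ether cannot participate.

Step 11
Reactants: 18 silyl ether
Product: 19 methyl (2E)-2-{(1S,2S)-2-[(2S,3R)-2-ethenyl-4-methylidene-5-oxooxolan-3-yl]-2-hydroxy-1-{[(2R)-2-methyloxirane-2-carbonyl]oxy}ethyl}-6-methylhepta-2,6-dienoate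
Conditions: HF·pyridine, pyridine, THF, 0 °C
Reagents that add atoms: none
Why: Fluoride-mediated cleavage of a secondary triethylsilyl ether under buffered acidic conditions, which are too mild for the epoxy ester and do not promote acyl migration from O9 to O8.

Step 12
Reactants: 19 C8 alcohol
Product: 20 methyl (2E)-2-{(1S,2S)-2-(acetyloxy)-2-[(2S,3S)-2-ethenyl-4-methylidene-5-oxooxolan-3-yl]-1-{[(2R)-2-methyloxirane-2-carbonyl]oxy}ethyl}-6-methylhepta-2,6-dienoate (seco-4,5 diene)
Conditions: Ac2O, pyridine, DMAP (cat.), CH2Cl2, 0 °C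
Reagents that add atoms: acetic anhydride, CC(=O)OC(C)=O
Why: Standard DMAP-catalysed acetylation of a secondary alcohol, fast enough at 0 °C to outrun acyl migration.

Step 13
Reactants: 20 seco-4,5 diene
Product: 21 methyl (3aS,4S,5S,6E,10Z,11aS)-4-(acetyloxy)-10-methyl-3-methylidene-5-{[(2R)-2-methyloxirane-2-carbonyl]oxy}-2-oxo-2,3,3a,4,5,8,9,11a-octahydrocyclodeca[b]furan-6-carboxylate (4,5-deoxy macrocycle)
Conditions: second-generation Hoveyda–Grubbs catalyst RuCl2(H2IMes)(=CH–C6H4-2-OiPr) (15 mol%, in portions), 1,4-benzoquinone (cat.), toluene (0.001 M), 80 °C, argon sparge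
Reagents that add atoms: none
Why: Ring-closing olefin metathesis: the ruthenium benzylidene exchanges onto the monosubstituted C5 vinyl group, the resulting alkylidene adds to the 1,1-disubstituted C4 alkene to give a ruthenacyclobutane, and cycloreversion forms C4=C5 and a ruthenium methylidene that leaves as ethylene. The closest known reaction type is ring-closing metathesis to ring-cis trisubstituted cyclodecenes and to ten-membered lactones. Ring A is closed between the two internal alkene carbons, so both terminal CH2 groups are lost and the new alkene is endocyclic in a ten-membered ring. No stereocentre is formed; the alkene geometry is set by ring strain, because in a ten-membered ring cis-fused to the lactone a trans trisubstituted alkene would be badly strained, so the isomer with C3 and C6 on one side should form. The step needs cyclisation instead of oligomerisation, and closure onto C4 instead of onto C10, which would cut off the C1–C4 chain and leave a cyclohexene. The cis C5/C8 relation on ring B and the ring-cis C1=C10 enoate fold the chain towards C4 at high dilution; C10 is a fully substituted, ester-bearing alkene carbon shielded by the C9 acyloxy group, and C11=C13 is electron-poor and could only give a four-membered ring.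

Step 14
Reactants: 21 4,5-deoxy macrocycle
Product: 22 CNP0159450.1 (target)
Conditions: mCPBA (1.1 equiv), NaHCO3, CH2Cl2, 0 °C
Reagents that add atoms: 3-chloroperbenzoic acid, OOC(=O)c1cccc(Cl)c1
Why: Prilezhaev epoxidation is stereospecific, so the ring-cis alkene gives the cis epoxide, and it is selective for the only electron-rich alkene; 1,3-allylic strain with C3 should keep C6–H in the alkene plane, which puts C7 and the body of ring A on one face, and attack on the open face places the epoxide oxygen anti to C7, trans to the lactone oxygen across C5–C6, the 4R,5S configuration of the target.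

Compound list
1 | (R)-2,3-O-isopropylideneglyceraldehyde, (4R)-2,2-dimethyl-1,3-dioxolane-4-carbaldehyde | O=C[C@H]1COC(C)(C)O1 | starting material
2 | methyl acrylate | C=CC(=O)OC | starting material
3 | methyl 2-{[(4R)-2,2-dimethyl-1,3-dioxolan-4-yl](hydroxy)methyl}prop-2-enoate (carbinol epimers) | C=C(C(=O)OC)C(O)[C@H]1COC(C)(C)O1 | intermediate
4 | methyl (2Z)-2-(bromomethyl)-3-[(4S)-2,2-dimethyl-1,3-dioxolan-4-yl]prop-2-enoate | COC(=O)/C(CBr)=C/[C@H]1COC(C)(C)O1 | intermediate
5 | acrolein | C=CC=O | starting material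
6 | methyl (3S,4S)-3-[(4S)-2,2-dimethyl-1,3-dioxolan-4-yl]-4-hydroxy-2-methylidenehex-5-enoate | C=C(C(=O)OC)[C@@H]([C@@H](O)C=C)[C@H]1COC(C)(C)O1 | intermediate
7 | (4S,5S)-4-[(4S)-2,2-dimethyl-1,3-dioxolan-4-yl]-5-ethenyl-3-methylideneoxolan-2-one | C=C1C(=O)O[C@@H](C=C)[C@H]1[C@H]1COC(C)(C)O1 | intermediate
8 | (4R,5S)-4-[(1S)-1,2-dihydroxyethyl]-5-ethenyl-3-methylideneoxolan-2-one | C=C1C(=O)O[C@@H](C=C)[C@H]1[C@H](O)CO | intermediate
9 | (4S,5S)-4-[(1S)-1,2-bis(triethylsilyloxy)ethyl]-5-ethenyl-3-methylideneoxolan-2-one | C=C1C(=O)O[C@@H](C=C)[C@H]1[C@H](O[Si](CC)(CC)CC)CO[Si](CC)(CC)CC | intermediate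
10 | (2S)-2-[(2S,3S)-2-ethenyl-4-methylidene-5-oxooxolan-3-yl]-2-(triethylsilyloxy)acetaldehyde | C=C1C(=O)O[C@@H](C=C)[C@H]1[C@H](O[Si](CC)(CC)CC)C=O | intermediate
11 | 4-methylpent-4-enal | C=C(C)CCC=O | starting material
12 | methyl (triphenylphosphoranylidene)acetate | COC(=O)C=P(c1ccccc1)(c1ccccc1)c1ccccc1 | starting material
13 | methyl iodo(triphenylphosphoranylidene)acetate | COC(=O)C(I)=P(c1ccccc1)(c1ccccc1)c1ccccc1 | intermediate
14 | methyl (2Z)-2-iodo-6-methylhepta-2,6-dienoate | COC(=O)/C(I)=C/CCC(C)=C | intermediate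
15 | methyl (2E)-2-{(1R,2S)-2-[(2S,3S)-2-ethenyl-4-methylidene-5-oxooxolan-3-yl]-1-hydroxy-2-(triethylsilyloxy)ethyl}-6-methylhepta-2,6-dienoate | C=C1C(=O)O[C@@H](C=C)[C@H]1[C@H](O[Si](CC)(CC)CC)[C@H](O)/C(C(=O)OC)=C\CCC(C)=C | intermediate
16 | (S)-2-methylglycidol, [(2S)-2-methyloxiran-2-yl]methanol | OC[C@@]1(C)CO1 | starting material
17 | (2R)-2-methyloxirane-2-carboxylic acid | OC(=O)[C@@]1(C)CO1 | intermediate
18 | methyl (2E)-2-{(1S,2S)-2-[(2S,3S)-2-ethenyl-4-methylidene-5-oxooxolan-3-yl]-1-{[(2R)-2-methyloxirane-2-carbonyl]oxy}-2-(triethylsilyloxy)ethyl}-6-methylhepta-2,6-dienoate | C=C1C(=O)O[C@@H](C=C)[C@H]1[C@H](O[Si](CC)(CC)CC)[C@@H](OC(=O)[C@@]1(C)CO1)/C(C(=O)OC)=C\CCC(C)=C | intermediate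
19 | methyl (2E)-2-{(1S,2S)-2-[(2S,3R)-2-ethenyl-4-methylidene-5-oxooxolan-3-yl]-2-hydroxy-1-{[(2R)-2-methyloxirane-2-carbonyl]oxy}ethyl}-6-methylhepta-2,6-dienoate | C=C1C(=O)O[C@@H](C=C)[C@H]1[C@H](O)[C@@H](OC(=O)[C@@]1(C)CO1)/C(C(=O)OC)=C\CCC(C)=C | intermediate
20 | methyl (2E)-2-{(1S,2S)-2-(acetyloxy)-2-[(2S,3S)-2-ethenyl-4-methylidene-5-oxooxolan-3-yl]-1-{[(2R)-2-methyloxirane-2-carbonyl]oxy}ethyl}-6-methylhepta-2,6-dienoate | C=C1C(=O)O[C@@H](C=C)[C@H]1[C@H](OC(C)=O)[C@@H](OC(=O)[C@@]1(C)CO1)/C(C(=O)OC)=C\CCC(C)=C | intermediate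
21 | methyl (3aS,4S,5S,6E,10Z,11aS)-4-(acetyloxy)-10-methyl-3-methylidene-5-{[(2R)-2-methyloxirane-2-carbonyl]oxy}-2-oxo-2,3,3a,4,5,8,9,11a-octahydrocyclodeca[b]furan-6-carboxylate | C=C1C(=O)O[C@H]2/C=C(C)\CC/C=C(C(=O)OC)\[C@H](OC(=O)[C@@]3(C)CO3)[C@@H](OC(C)=O)[C@@H]12 | intermediate
22 | methyl (3aR,4S,5S,6E,10R,11S,11aR)-4-(acetyloxy)-10,11-epoxy-10-methyl-3-methylidene-5-{[(2R)-2-methyloxirane-2-carbonyl]oxy}-2-oxo-2,3,3a,4,5,8,9,10,11,11a-decahydrocyclodeca[b]furan-6-carboxylate (CNP0159450.1) | C=C1C(=O)O[C@@H]2[C@H]1[C@H](OC(C)=O)[C@@H](OC(=O)[C@@]1(C)CO1)/C(C(=O)OC)=C\CC[C@@]1(C)O[C@@H]21 | target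

Total step count: 14 (steps 7 and 9 prepare the two side fragments).
Longest linear sequence: 12 steps (1–6, 8, 10–14), from 1 to 22.

Steps most likely to fail

1. Step 13. The C5 alkylidene may close onto C10 instead of C4, cutting off the C1–C4 chain and leaving a cyclohexene, or the hindered C4 alkene may be engaged so slowly that oligomerisation through the vinyl group takes over. Fallback: relay ring-closing metathesis, which delivers the carbene to C4 first. It sets out from ylide 12 and aldehyde 10 and returns at 21.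
   - Wittig reaction of purchased 5,5-dimethoxypentan-2-one with the ylide from purchased (hex-5-en-1-yl)triphenylphosphonium bromide (NaHMDS, THF) would give the acetal 10,10-dimethoxy-7-methyldeca-1,6-diene F1. Aqueous HCl in acetone then frees the aldehyde 4-methyldeca-4,9-dienal F2; the geometry of its internal alkene is irrelevant.
   - F2 takes the place of 11 in step 7 (12, NIS, via 13) and gives the relay iodoenoate methyl (2Z)-2-iodo-6-methyldodeca-2,6,11-trienoate F3.
   - Coupling of F3 with 10 as in step 8 gives the relay alcohol F4. The operations of steps 10–12 (acid 17 under Mitsunobu conditions, HF·pyridine, Ac2O) then give the relay epoxy ester F5, the relay C8 alcohol F6 and the relay acetate F7. F7 is 20 with a hex-5-enylidene arm in place of the terminal methylene on C4.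
   - With the same ruthenium catalyst the carbene should enter at the unhindered terminal alkene of the arm, expel cyclopentene and so be placed on C4. From there the only ring it can close is ring A, onto the C5 vinyl group, which gives 21.

2. Step 10. The carboxylate may attack C1 in an SN2′ sense, or the hindered displacement at C9 may be too slow, so that the C9 configuration or the ester position is lost. Fallback: oxidation and reduction in place of inversion. It sets out from alcohol 15 and returns at ester 18.
   - Dess–Martin periodinane (NaHCO3, CH2Cl2, 0 °C) would oxidise 15, whatever its epimer composition at C9, to the alkylidene keto ester F8.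
   - Luche reduction (NaBH4, CeCl3·7H2O, MeOH, −78 °C) should deliver hydride to the ketone under non-chelation control of the C8 silyl ether. For a hydride nucleophile this gives the 8,9-syn relationship, the (9S) alcohol F9.
   - Yamaguchi esterification of F9 with acid 17 (2,4,6-trichlorobenzoyl chloride, Et3N, then DMAP, toluene) proceeds with retention and gives 18.

3. Step 14. The peracid may attack the other face of C4=C5 and give the epimeric cis epoxide. Fallback: a halohydrin sequence, which places the oxygen on the face opposite to the one an electrophile prefers. It sets out from 21 and returns at 22.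
   - NBS in THF/H2O at 0 °C would form the bromonium ion on the face the peracid chose, and water opens it at the tertiary C4 from the other side to give the (4R,5R) bromohydrin F10.
   - Ag2O in MeCN then closes the epoxide by backside displacement of bromide at C5 and gives 22.

Further compounds
F1 | step 13 | 10,10-dimethoxy-7-methyldeca-1,6-diene (E/Z mixture at C6=C7) | COC(OC)CCC(C)=CCCCC=C
F2 | step 13 | 4-methyldeca-4,9-dienal (E/Z mixture at C4=C5) | O=CCCC(C)=CCCCC=C
F3 | step 13 | methyl (2Z)-2-iodo-6-methyldodeca-2,6,11-trienoate (E/Z mixture at C6=C7) | COC(=O)/C(I)=C/CCC(C)=CCCCC=C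
F4 | step 13 | methyl (2E)-2-{(1R,2S)-2-[(2S,3S)-2-ethenyl-4-methylidene-5-oxooxolan-3-yl]-1-hydroxy-2-(triethylsilyloxy)ethyl}-6-methyldodeca-2,6,11-trienoate | C=C1C(=O)O[C@@H](C=C)[C@H]1[C@H](O[Si](CC)(CC)CC)[C@H](O)/C(C(=O)OC)=C\CCC(C)=CCCCC=C
F5 | step 13 | methyl (2E)-2-{(1S,2S)-2-[(2S,3S)-2-ethenyl-4-methylidene-5-oxooxolan-3-yl]-1-{[(2R)-2-methyloxirane-2-carbonyl]oxy}-2-(triethylsilyloxy)ethyl}-6-methyldodeca-2,6,11-trienoate | C=C1C(=O)O[C@@H](C=C)[C@H]1[C@H](O[Si](CC)(CC)CC)[C@@H](OC(=O)[C@@]1(C)CO1)/C(C(=O)OC)=C\CCC(C)=CCCCC=C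
F6 | step 13 | methyl (2E)-2-{(1S,2S)-2-[(2S,3R)-2-ethenyl-4-methylidene-5-oxooxolan-3-yl]-2-hydroxy-1-{[(2R)-2-methyloxirane-2-carbonyl]oxy}ethyl}-6-methyldodeca-2,6,11-trienoate | C=C1C(=O)O[C@@H](C=C)[C@H]1[C@H](O)[C@@H](OC(=O)[C@@]1(C)CO1)/C(C(=O)OC)=C\CCC(C)=CCCCC=C
F7 | step 13 | methyl (2E)-2-{(1S,2S)-2-(acetyloxy)-2-[(2S,3S)-2-ethenyl-4-methylidene-5-oxooxolan-3-yl]-1-{[(2R)-2-methyloxirane-2-carbonyl]oxy}ethyl}-6-methyldodeca-2,6,11-trienoate | C=C1C(=O)O[C@@H](C=C)[C@H]1[C@H](OC(C)=O)[C@@H](OC(=O)[C@@]1(C)CO1)/C(C(=O)OC)=C\CCC(C)=CCCCC=C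
F8 | step 10 | methyl (2E)-2-{(2S)-2-[(2S,3S)-2-ethenyl-4-methylidene-5-oxooxolan-3-yl]-2-(triethylsilyloxy)acetyl}-6-methylhepta-2,6-dienoate | C=C1C(=O)O[C@@H](C=C)[C@H]1[C@H](O[Si](CC)(CC)CC)C(=O)/C(C(=O)OC)=C\CCC(C)=C
F9 | step 10 | methyl (2E)-2-{(1S,2S)-2-[(2S,3S)-2-ethenyl-4-methylidene-5-oxooxolan-3-yl]-1-hydroxy-2-(triethylsilyloxy)ethyl}-6-methylhepta-2,6-dienoate | C=C1C(=O)O[C@@H](C=C)[C@H]1[C@H](O[Si](CC)(CC)CC)[C@@H](O)/C(C(=O)OC)=C\CCC(C)=C
F10 | step 14 | methyl (3aR,4S,5S,6E,10R,11R,11aR)-4-(acetyloxy)-11-bromo-10-hydroxy-10-methyl-3-methylidene-5-{[(2R)-2-methyloxirane-2-carbonyl]oxy}-2-oxo-2,3,3a,4,5,8,9,10,11,11a-decahydrocyclodeca[b]furan-6-carboxylate | C=C1C(=O)O[C@@H]2[C@H]1[C@H](OC(C)=O)[C@@H](OC(=O)[C@@]1(C)CO1)/C(C(=O)OC)=C\CC[C@@](C)(O)[C@@H]2Br
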